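If every initiator begins one chain and the protic impurity takes its own amount of free monomer, then a charge has a ceiling length, the target degree of polymerisation: free monomer charged less protic impurity charged, divided by initiator charged, reached at full conversion. For red this is 90.0, and for violet it is 15.0.

| flask | free monomer | protic impurity | initiator | remark | time |
|---|---|---|---|---|---|
| epsilon | 0.071 M | 0.020 M | 2 mM | run made earlier |  |
| eta | 0.27 M | 0.020 M | 2 mM | run made earlier |  |
| red | 0.20 M | 0.0200 M | 2.0 mM |  | 2.5 h |
| violet | 0.050 M | 0.0200 M | 2.0 mM |  | 2.5 h |

| run | time / h | monomer in chains / % | free monomer / % |
|---|---|---|---|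
| epsilon | 0.333 | 0.6 | 92.8 |
| epsilon | 0.833 | 2.4 | 84.4 |
| epsilon | 1.50 | 6.1 | 74.8 |
| epsilon | 2.50 | 13.5 | 63.0 |
| eta | 0.200 | 0.7 | 95.6 |
| eta | 0.500 | 2.2 | 91.2 |
| eta | 1.00 | 8.2 | 84.1 |
| eta | 2.50 | 28.8 | 64.0 |

(standard deviation of a reading: 0.5 percentage points)

* which of the two ends with the longer chains by the average number of monomer units in a chain (chains begun, living or dead) ("neither" if they lie within 10%) (red / violet / neither)
* average number of monomer units in a chain (chains begun, living or dead) at the end, red
* average number of monomer units in a chain (chains begun, living or dead) at the end, violet

- the average divides the monomer in chains by the number of chains begun, living and dead together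
- the earlier runs do not show the number of chains; that part of a forecast is a guess

The eta run supports the impurity term as a reading: at 2.50 h it is missing 7.20% of its charge, and its protic impurity amounts to 7.41% of that charge.

The rule stops working where conversion is incomplete, and the ratio of monomer in chains to the usable share shows where that is. At 2.50 h the eta run has filled 31.1% of its usable share, the epsilon run 18.8%. So the ceiling is no forecast for 2.5 h. My own reckoning multiplies each ceiling by the fill of the run nearest in charge and counts all initiator as begun, which the runs do not show. Red, closer to eta, comes to about 28.0. Violet, closer to epsilon, comes to about 2.82.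

The forecast also says red, with 32 for red and 6.6 for violet, on the ground that “This fits initiation that is first order in monomer”. For violet my figure lies lower than the forecast's.

The simulation gives 28.9 for red and 6.51 for violet.

    free monomer + living end → monomer in chains + living end, rate k1*[living end]*[free monomer] (k = 0.0290 M⁻¹ s⁻¹)
    free monomer + initiator → living end + monomer in chains (k = 0.00140 M⁻¹ s⁻¹)
    protic impurity + free monomer → quenched substrate (k = 0.00340 M⁻¹ s⁻¹)

Red stands at 32.1% of its ceiling after 2.5 h, and left until 25.0 h it reaches 89.8. The neighbouring flask is red charged with 0.0080 M of initiator, which lowers the ceiling to 22.5. At 2.50 h it has 26.5% of its free monomer left, and its length of 20.5 is 90.9% of that ceiling.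

(All runs come from a simulation with made-up constants; noise was put on by code.)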